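Numbering: ring A is the benzo ring (C3a to C7a), ring B is O1–C2–C3–C3a–C7a, ring C is the pendant guaiacyl ring, and the side chain C1'–C2'–C3' sits on C5. The retrosynthesis cuts first C5–C1' (aryl–acyl bond, side chain from (S)-lactate), then C2–C3 of ring B, then O1–C2 (benzyl aryl ether).
Enabling feature: C2 is alpha to O1 and benzylic to the electron-rich ring C, so in the opened ether its CH2 is a strongly hydridic C–H donor. It lies 1,5 to C3, which is benzylic on ring A and can be made a carbene from the acetyl oxidation level. The rigid C3a–C7a–O1 edge of ring A is the built-in tether.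
Forward: rings A and C are bought. Bromination at C5, Mitsunobu etherification and hydrazone formation follow, then MnO2 with a chiral dirhodium carboxylate closes ring B by carbene C–H insertion. This sets C2 and C3 in one operation from an achiral acetophenone, and the only helper (the hydrazone nitrogen) leaves as N2 in that step.
The route then epimerises C2 to trans, joins the chain by Br/Li exchange and acylation with a lactate Weinreb amide (C5–C1'), removes both silyl groups and reduces the ketone.
Stereochemistry: C3 comes from the catalyst. C2 is first cis (kinetic) and then trans by thermodynamic relay from C3. C2' comes from ethyl (S)-lactate, and C1' from Cram-chelate hydride delivery under control of C2'.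

Key step: step 6

Assumption: the sense of induction at C3 is written for Rh2(S-PTAD)4 (dirhodium tetrakis[(S)-N-phthaloyl-adamantylglycinate]) by analogy with related insertions. Both antipodes of the catalyst are available, and the antipode would be taken if the sense proved opposite.

Step 1
Reactants: 1 1-(2-hydroxy-3-methoxyphenyl)ethanone
Product: 2 1-(5-bromo-2-hydroxy-3-methoxyphenyl)ethanone
Conditions: NBS, MeCN, 0 °C to rt
Reagents that add atoms: N-bromosuccinimide, O=C1CCC(=O)N1Br
Why: Electrophilic aromatic bromination should go to the only open position activated by the free phenol, C5 (para to OH, meta to the acetyl group), as it does in ortho-vanillin, and it plants the handle for the later side-chain coupling.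

Step 2
Reactants: 3 vanillin
Product: 4 3-methoxy-4-(triisopropylsilyloxy)benzaldehyde
Conditions: TIPSCl, imidazole, DMF, rt
Reagents that add atoms: triisopropylsilyl chloride, CC(C)[Si](Cl)(C(C)C)C(C)C
Why: Imidazole-promoted silylation of a phenol is routine, and the bulky TIPS ether is chosen because it must survive hydrazine, TFA and n-BuLi yet leave with fluoride without hydrogenolysis or strong acid.

Step 3
Reactants: 4 3-methoxy-4-(triisopropylsilyloxy)benzaldehyde
Product: 5 [3-methoxy-4-(triisopropylsilyloxy)phenyl]methanol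
Conditions: NaBH4, MeOH, 0 °C
Reagents that add atoms: none
Why: Borohydride reduction of an aromatic aldehyde is fast at 0 °C and leaves the hindered aryl silyl ether untouched.

Step 4
Reactants: 2 1-(5-bromo-2-hydroxy-3-methoxyphenyl)ethanone; 5 [3-methoxy-4-(triisopropylsilyloxy)phenyl]methanol
Product: 6 1-[5-bromo-3-methoxy-2-{[3-methoxy-4-(triisopropylsilyloxy)benzyl]oxy}phenyl]ethanone
Conditions: PPh3, DIAD, THF, 0 °C to rt
Reagents that add atoms: none
Why: Mitsunobu etherification of an acidic (acyl- and bromo-substituted) phenol with a primary benzylic alcohol forms the O1–CH2 bond under neutral conditions that spare the aryl silyl ether.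

Step 5
Reactants: 6 1-[5-bromo-3-methoxy-2-{[3-methoxy-4-(triisopropylsilyloxy)benzyl]oxy}phenyl]ethanone
Product: 7 hydrazone of ketone 6 (C=N geometry of no consequence)
Conditions: N2H4·H2O (excess), AcOH (cat.), EtOH, 70 °C
Reagents that add atoms: hydrazine (used as the hydrate), NN
Why: Condensation of an aryl methyl ketone with excess hydrazine gives the free hydrazone (the excess suppresses azine formation) and so brings the future C3 to the level from which a diazo group can be made.

Step 6
Reactants: 7 hydrazone of ketone 6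
Product: 9 (2R,3S)-5-bromo-7-methoxy-2-[3-methoxy-4-(triisopropylsilyloxy)phenyl]-3-methyl-2,3-dihydrobenzofuran (cis), via aryl methyl diazoalkane 8 (not isolated)
Conditions: MnO2 (activated), CH2Cl2, 0 °C, filtration; then slow addition to Rh2(S-PTAD)4 (1 mol %), CH2Cl2, −20 °C to 0 °C
Reagents that add atoms: none
Why: MnO2 dehydrogenates hydrazone 7 to the diazoalkane 8, Rh2(S-PTAD)4 expels N2 from 8 to give a donor/donor (aryl, methyl) rhodium carbene at the future C3, and this carbene draws a hydride from the OCH2 group that lies 1,5 to it while the developing oxocarbenium carbon (future C2) bonds to C3 in the same highly asynchronous event that releases the catalyst. The closest known reaction type is the enantioselective intramolecular C–H insertion of donor/donor rhodium carbenes, generated with MnO2 from hydrazones of 2-(benzyloxy)aryl ketones, which gives 2,3-disubstituted 2,3-dihydrobenzofurans. Ring B closes by 1,5-insertion through a five-membered cyclic transition state built from C3, C3a, C7a, O1 and C2, the only ring size the rigid ortho tether allows. C3 is set by the chiral carboxylate pocket of the catalyst, which leaves one face of the carbene open to the incoming C–H bond, and C2 is set relative to C3 by the compact hydride-transfer and rebound geometry, which places ring C and the methyl group on the same side (cis, the usual kinetic outcome of this insertion). The step needs insertion to outrun 1,2-hydride migration from the carbene methyl group and azine formation, and the substrate secures this because the reacting C–H is both alpha to O1 and benzylic to the para-silyloxy ring C, hence strongly hydridic, and because the flanking C7 methoxy group twists the OCH2Ar arm out of the plane of ring A toward the carbene, with the bulky ligand, low temperature and slow addition of 8 helping further. The aryl bromide, silyl ether and methyl ethers should be inert to the weakly electrophilic carbene.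

Step 7
Reactants: 9 (2R,3S)-cis-bromodihydrobenzofuran
Product: 10 (2S,3S)-5-bromo-7-methoxy-2-[3-methoxy-4-(triisopropylsilyloxy)phenyl]-3-methyl-2,3-dihydrobenzofuran (trans)
Conditions: TFA, CH2Cl2 (dilute), −20 °C to 0 °C
Reagents that add atoms: none
Why: Acid-promoted reversible heterolysis of the benzylic C2–O1 bond (para-silyloxybenzyl cation and ring A phenol) followed by reclosure equilibrates C2 alone, so the untouched C3 stereocentre should steer ring C to the less crowded trans face under thermodynamic control, a known cis-to-trans isomerisation of 2-aryl-2,3-dihydrobenzofurans.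

Step 8
Reactants: 11 ethyl (S)-lactate
Product: 12 ethyl (S)-2-(tert-butyldimethylsilyloxy)propanoate
Conditions: TBSCl, imidazole, DMF, 0 °C to rt
Reagents that add atoms: tert-butyldimethylsilyl chloride, CC(C)(C)[Si](C)(C)Cl
Why: Imidazole-promoted silylation of a secondary alcohol does not touch the stereocentre that becomes C2' of the target.

Step 9
Reactants: 12 ethyl (S)-2-(tert-butyldimethylsilyloxy)propanoate
Product: 13 (S)-2-(tert-butyldimethylsilyloxy)-N-methoxy-N-methylpropanamide
Conditions: MeNH(OMe)·HCl, i-PrMgCl, THF, −20 °C to 0 °C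
Reagents that add atoms: N,O-dimethylhydroxylamine hydrochloride, CNOC.Cl
Why: Aminolysis of the ester by the chloromagnesium amide (Weinreb amide formation) is faster than enolisation at low temperature, so the S configuration should be kept.

Step 10
Reactants: 10 (2S,3S)-trans-bromodihydrobenzofuran; 13 (S)-2-(tert-butyldimethylsilyloxy)-N-methoxy-N-methylpropanamide
Product: 15 (S)-2-(tert-butyldimethylsilyloxy)-1-{(2S,3S)-7-methoxy-2-[3-methoxy-4-(triisopropylsilyloxy)phenyl]-3-methyl-2,3-dihydrobenzofuran-5-yl}propan-1-one, via aryllithium 14 (not isolated)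
Conditions: n-BuLi, THF, −78 °C; then 13, −78 °C to −30 °C; aq NH4Cl
Reagents that add atoms: n-butyllithium, [Li]CCCC (gives the lithium atom of 14; no atom of it stays in 15)
Why: Bromine–lithium exchange outruns any ortho- or benzylic deprotonation at −78 °C, and the Weinreb ketone synthesis stops at the chelated tetrahedral adduct, so the C5–C1' bond should form without over-addition or loss of the lactate stereocentre.

Step 11
Reactants: 15 bis-silylated ketone
Product: 16 (S)-2-hydroxy-1-[(2S,3S)-2-(4-hydroxy-3-methoxyphenyl)-7-methoxy-3-methyl-2,3-dihydrobenzofuran-5-yl]propan-1-one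
Conditions: TBAF, AcOH (1:1), THF, 0 °C to rt
Reagents that add atoms: none
Why: Fluoride cleaves both Si–O bonds, while the acetic acid buffer keeps the medium non-basic so that the alpha-hydroxy ketone should neither racemise nor undergo an alpha-ketol shift.

Step 12
Reactants: 16 alpha-hydroxy ketone
Product: 17 (1R,2S)-1-[(2S,3S)-2-(4-hydroxy-3-methoxyphenyl)-7-methoxy-3-methyl-2,3-dihydrobenzofuran-5-yl]propane-1,2-diol (target)
Conditions: Zn(BH4)2 (ethereal solution, excess), Et2O–THF, −30 °C to 0 °C; aq NH4Cl
Reagents that add atoms: none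
Why: In this chelation-controlled reduction (Cram chelate model) zinc ties the carbonyl oxygen and the alpha-oxygen into a five-membered ring, and hydride arrives from the face that carries H rather than CH3 of the S centre, which should give the anti (erythro) 1R,2S diol.

Compound list
1 | 1-(2-hydroxy-3-methoxyphenyl)ethanone | CC(=O)c1cccc(OC)c1O | starting material
2 | 1-(5-bromo-2-hydroxy-3-methoxyphenyl)ethanone | CC(=O)c1cc(Br)cc(OC)c1O | intermediate
3 | vanillin | COc1cc(C=O)ccc1O | starting material
4 | 3-methoxy-4-(triisopropylsilyloxy)benzaldehyde | COc1cc(C=O)ccc1O[Si](C(C)C)(C(C)C)C(C)C | intermediate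
5 | [3-methoxy-4-(triisopropylsilyloxy)phenyl]methanol | COc1cc(CO)ccc1O[Si](C(C)C)(C(C)C)C(C)C | intermediate
6 | 1-[5-bromo-3-methoxy-2-{[3-methoxy-4-(triisopropylsilyloxy)benzyl]oxy}phenyl]ethanone | CC(=O)c1cc(Br)cc(OC)c1OCc1ccc(O[Si](C(C)C)(C(C)C)C(C)C)c(OC)c1 | intermediate
7 | hydrazone of 6 (C=N geometry undefined) | CC(=NN)c1cc(Br)cc(OC)c1OCc1ccc(O[Si](C(C)C)(C(C)C)C(C)C)c(OC)c1 | intermediate
8 | 1-aryl-1-diazoethane derived from 7 (not isolated) | CC(=[N+]=[N-])c1cc(Br)cc(OC)c1OCc1ccc(O[Si](C(C)C)(C(C)C)C(C)C)c(OC)c1 | intermediate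
9 | (2R,3S)-5-bromo-7-methoxy-2-[3-methoxy-4-(triisopropylsilyloxy)phenyl]-3-methyl-2,3-dihydrobenzofuran (cis) | COc1cc([C@@H]2Oc3c(OC)cc(Br)cc3[C@@H]2C)ccc1O[Si](C(C)C)(C(C)C)C(C)C | intermediate
10 | (2S,3S)-5-bromo-7-methoxy-2-[3-methoxy-4-(triisopropylsilyloxy)phenyl]-3-methyl-2,3-dihydrobenzofuran (trans) | COc1cc([C@H]2Oc3c(OC)cc(Br)cc3[C@@H]2C)ccc1O[Si](C(C)C)(C(C)C)C(C)C | intermediate
11 | ethyl (S)-lactate | CCOC(=O)[C@H](C)O | starting material
12 | ethyl (S)-2-(tert-butyldimethylsilyloxy)propanoate | CCOC(=O)[C@H](C)O[Si](C)(C)C(C)(C)C | intermediate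
13 | (S)-2-(tert-butyldimethylsilyloxy)-N-methoxy-N-methylpropanamide | CON(C)C(=O)[C@H](C)O[Si](C)(C)C(C)(C)C | intermediate
14 | (2S,3S)-5-lithio analogue of 10 (not isolated) | COc1cc([C@H]2Oc3c(OC)cc([Li])cc3[C@@H]2C)ccc1O[Si](C(C)C)(C(C)C)C(C)C | intermediate
15 | (S)-2-(tert-butyldimethylsilyloxy)-1-{(2S,3S)-7-methoxy-2-[3-methoxy-4-(triisopropylsilyloxy)phenyl]-3-methyl-2,3-dihydrobenzofuran-5-yl}propan-1-one | COc1cc([C@H]2Oc3c(OC)cc(C(=O)[C@H](C)O[Si](C)(C)C(C)(C)C)cc3[C@@H]2C)ccc1O[Si](C(C)C)(C(C)C)C(C)C | intermediate
16 | (S)-2-hydroxy-1-[(2S,3S)-2-(4-hydroxy-3-methoxyphenyl)-7-methoxy-3-methyl-2,3-dihydrobenzofuran-5-yl]propan-1-one | COc1cc([C@H]2Oc3c(OC)cc(C(=O)[C@H](C)O)cc3[C@@H]2C)ccc1O | intermediate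
17 | (1R,2S)-1-[(2S,3S)-2-(4-hydroxy-3-methoxyphenyl)-7-methoxy-3-methyl-2,3-dihydrobenzofuran-5-yl]propane-1,2-diol | COc1cc([C@H]2Oc3c(OC)cc([C@@H](O)[C@H](C)O)cc3[C@@H]2C)ccc1O | target

Total step count: 12. Longest linear sequence: 9 steps (steps 2, 3, 4, 5, 6, 7, 10, 11, 12).

Steps most likely to fail

Step 6. The insertion may be outrun by 1,2-hydride migration from the carbene methyl group or by azine formation, or the catalyst may discriminate the carbene faces poorly with so small a donor group. The fallback changes the carbene class to a donor/acceptor carbene, in which an ester with no hydrogen to migrate stands in for the methyl group. It sets out from 6 and comes back at 10, so steps 5 to 7 are bypassed.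
- Riley oxidation of the acetyl group of 6 (SeO2, pyridine, 90 °C) should give the arylglyoxylic acid F1. Me3SiCHN2 (toluene–MeOH) converts this into the methyl arylglyoxylate F2.
- Condensation with TsNHNH2 gives the tosylhydrazone F3. DBU (CH2Cl2, rt, Bamford–Stevens type loss of sulfinate) then gives the methyl aryldiazoacetate F4.
- Rh2(R-PTTL)4 (dirhodium tetrakis[N-phthaloyl-(R)-tert-leucinate], toluene, −60 °C) should close the same C2–C3 bond by the well-established enantioselective insertion, giving the cis ester F5. Here the catalyst fixes C2.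
- DBU in warm toluene, a base that spares the aryl silyl ether, epimerises the acidic C3 to give the trans ester F6.
- i-Bu2AlH (CH2Cl2, −78 °C to 0 °C) reduces this to the primary alcohol F7, TsCl with pyridine gives the tosylate F8, and LiEt3BH (THF, 0 °C) replaces the sulfonate by hydride to give 10.

Step 7. Equilibration may stay incomplete, the C3 configuration may erode through loss of the C3 hydrogen from the open cation (E1 or hydride shift), or the silyl group may be lost. The fallback moves the epimerisation to a later, push–pull activated stage, where it runs through a neutral para-quinone methide instead of a cation made by strong acid. It sets out from 9 and comes back at 16.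
- The cis bromide 9 is treated with n-BuLi (THF, −78 °C) to give the cis aryllithium F9, which is acylated with 13 to give the cis bis-silylated ketone F10.
- TBAF with AcOH gives the cis hydroxy ketone F11.
- In F11 the free para-phenol of ring C pushes and the para-acyl aryloxide of ring A is a far better leaving group. A trace of camphorsulfonic acid in CH2Cl2 at rt should therefore open and reclose the C2–O1 bond and deliver the trans isomer 16.

Step 12. Facial selectivity may be poor if zinc phenoxide aggregation weakens the five-membered chelate. The fallback replaces substrate control by catalyst control and reverses the order of reduction and deprotection. It sets out from 15 and comes back at 17.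
- Noyori-type asymmetric transfer hydrogenation of 15 with RuCl(p-cymene)[(S,S)-TsDPEN] (HCO2H–Et3N 5:2, rt) places hydride according to the aryl group. It should give the (1R,2S) bis-silylated alcohol F12.
- TBAF with AcOH (THF, 0 °C to rt) then frees 17.

Further compounds
F1 | step 6 | 2-[5-bromo-3-methoxy-2-{[3-methoxy-4-(triisopropylsilyloxy)benzyl]oxy}phenyl]-2-oxoacetic acid | OC(=O)C(=O)c1cc(Br)cc(OC)c1OCc1ccc(O[Si](C(C)C)(C(C)C)C(C)C)c(OC)c1
F2 | step 6 | methyl 2-[5-bromo-3-methoxy-2-{[3-methoxy-4-(triisopropylsilyloxy)benzyl]oxy}phenyl]-2-oxoacetate | COC(=O)C(=O)c1cc(Br)cc(OC)c1OCc1ccc(O[Si](C(C)C)(C(C)C)C(C)C)c(OC)c1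
F3 | step 6 | tosylhydrazone of F2 (C=N geometry undefined) | COC(=O)C(=NNS(=O)(=O)c1ccc(C)cc1)c1cc(Br)cc(OC)c1OCc1ccc(O[Si](C(C)C)(C(C)C)C(C)C)c(OC)c1
F4 | step 6 | methyl 2-[5-bromo-3-methoxy-2-{[3-methoxy-4-(triisopropylsilyloxy)benzyl]oxy}phenyl]-2-diazoacetate | COC(=O)C(=[N+]=[N-])c1cc(Br)cc(OC)c1OCc1ccc(O[Si](C(C)C)(C(C)C)C(C)C)c(OC)c1
F5 | step 6 | methyl (2S,3R)-5-bromo-7-methoxy-2-[3-methoxy-4-(triisopropylsilyloxy)phenyl]-2,3-dihydrobenzofuran-3-carboxylate (cis) | COc1cc([C@H]2Oc3c(OC)cc(Br)cc3[C@H]2C(=O)OC)ccc1O[Si](C(C)C)(C(C)C)C(C)C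
F6 | step 6 | methyl (2S,3S)-5-bromo-7-methoxy-2-[3-methoxy-4-(triisopropylsilyloxy)phenyl]-2,3-dihydrobenzofuran-3-carboxylate (trans) | COc1cc([C@H]2Oc3c(OC)cc(Br)cc3[C@@H]2C(=O)OC)ccc1O[Si](C(C)C)(C(C)C)C(C)C
F7 | step 6 | {(2S,3R)-5-bromo-7-methoxy-2-[3-methoxy-4-(triisopropylsilyloxy)phenyl]-2,3-dihydrobenzofuran-3-yl}methanol (trans) | COc1cc([C@H]2Oc3c(OC)cc(Br)cc3[C@@H]2CO)ccc1O[Si](C(C)C)(C(C)C)C(C)C
F8 | step 6 | {(2S,3R)-5-bromo-7-methoxy-2-[3-methoxy-4-(triisopropylsilyloxy)phenyl]-2,3-dihydrobenzofuran-3-yl}methyl 4-methylbenzenesulfonate (trans) | COc1cc([C@H]2Oc3c(OC)cc(Br)cc3[C@@H]2COS(=O)(=O)c4ccc(C)cc4)ccc1O[Si](C(C)C)(C(C)C)C(C)C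
F9 | step 7 | (2R,3S)-5-lithio analogue of 9 (cis, not isolated) | COc1cc([C@@H]2Oc3c(OC)cc([Li])cc3[C@@H]2C)ccc1O[Si](C(C)C)(C(C)C)C(C)C
F10 | step 7 | (S)-2-(tert-butyldimethylsilyloxy)-1-{(2R,3S)-7-methoxy-2-[3-methoxy-4-(triisopropylsilyloxy)phenyl]-3-methyl-2,3-dihydrobenzofuran-5-yl}propan-1-one (cis) | COc1cc([C@@H]2Oc3c(OC)cc(C(=O)[C@H](C)O[Si](C)(C)C(C)(C)C)cc3[C@@H]2C)ccc1O[Si](C(C)C)(C(C)C)C(C)C
F11 | step 7 | (S)-2-hydroxy-1-[(2R,3S)-2-(4-hydroxy-3-methoxyphenyl)-7-methoxy-3-methyl-2,3-dihydrobenzofuran-5-yl]propan-1-one (cis) | COc1cc([C@@H]2Oc3c(OC)cc(C(=O)[C@H](C)O)cc3[C@@H]2C)ccc1O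
F12 | step 12 | (1R,2S)-2-(tert-butyldimethylsilyloxy)-1-{(2S,3S)-7-methoxy-2-[3-methoxy-4-(triisopropylsilyloxy)phenyl]-3-methyl-2,3-dihydrobenzofuran-5-yl}propan-1-ol | COc1cc([C@H]2Oc3c(OC)cc([C@@H](O)[C@H](C)O[Si](C)(C)C(C)(C)C)cc3[C@@H]2C)ccc1O[Si](C(C)C)(C(C)C)C(C)C
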